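**Retrosynthetic overview**
1. Target 18 ⇐ triol 15 by three late acyl operations (C‑15 allyl malonate, C‑18 angelate, de‑allylation).
2. 15 ⇐ diacid 14 (LiAlH4); ring B of 14 is closed last through the C8–C9 bond by a cathodic ketyl–olefin 6‑exo cyclisation of seco keto‑alkene 13, which sets C‑8 and C‑9.
3. 13 ⇐ Z‑Wittig of ring‑A keto‑aldehyde 6 with C5 ylide 12, which carries C‑13 from methyl hydrogen (S)‑3‑methylglutarate 7.
4. 6 ⇐ dehydroabietic acid 1 read in reverse: abietane C‑4 becomes labdane C‑10 (its CO2H carbon becomes C‑9), abietane C‑10 becomes C‑4 (aromatic C‑9 becomes C‑18), and C‑5 to C‑8 are kept. After RuO4 degradation of the arene, the normal‑series A ring of 1 is the ent‑labdane A ring with C‑4, C‑5 and C‑10 correct.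
5. Ring order: ring A is bought in 1; ring B is the only ring formed (step 9).

Assumption: methyl hydrogen (S)‑3‑methylglutarate (7) and allyl hydrogen malonate are taken as catalogue compounds; positions are given in labdane numbering.

**Step 1**
Reactants: 1 dehydroabietic acid
Product: 2 dehydroabietinol
Conditions: LiAlH4 (2.5 equiv), THF, 0 °C → reflux, 4 h; aqueous work-up
Reagents that add atoms: none
Why: LiAlH4 reduction of the hindered equatorial carboxylic acid to the neopentyl primary alcohol, with no stereocentre touched.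

**Step 2**
Reactants: 2 dehydroabietinol
Product: 3 dehydroabietyl acetate
Conditions: Ac2O, pyridine, DMAP (cat.), CH2Cl2, rt
Reagents that add atoms: acetic anhydride (CC(=O)OC(C)=O)
Why: O‑acetylation keeps this carbon (future C‑9) at the alcohol level and different from the CO2H groups made next, so the otherwise meso‑type cyclohexane of 4 stays chiral.

**Step 3**
Reactants: 3 dehydroabietyl acetate
Product: 4 (1S,2S,3R)-3-(acetoxymethyl)-2-(2-carboxyethyl)-1,3-dimethylcyclohexane-1-carboxylic acid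
Conditions: RuCl3·xH2O (5 mol %), NaIO4 (18 equiv), CCl4/MeCN/H2O 2:2:3, rt, 24–48 h
Reagents that add atoms: sodium periodate ([Na+].[O-]I(=O)(=O)=O), water (O)
Why: Catalytic RuO4 arene degradation burns the trialkylbenzene ring down to its two ipso carbons, which stay as CO2H on the quaternary ring carbon (future C‑18) and on the chain (future C‑8), while the three sp3 stereocentres are untouched.

**Step 4**
Reactants: 4 (1S,2S,3R)-3-(acetoxymethyl)-2-(2-carboxyethyl)-1,3-dimethylcyclohexane-1-carboxylic acid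
Product: 5 (1S,2S,3R)-3-(hydroxymethyl)-1,3-dimethyl-2-(3-oxobutyl)cyclohexane-1-carboxylic acid
Conditions: MeLi (6.5 equiv), THF, −20 → 0 °C, 2 h; inverse quench into cold 1 M HCl; crude used at once (avoid acid and heat, δ‑lactonisation)
Reagents that add atoms: methyllithium ([Li]C)
Why: Organolithium ketone synthesis via the stable dilithio gem‑diolate takes place only at the unhindered chain carboxylate, the α,α‑disubstituted ring carboxylate is inert at 0 °C, and the acetate is cleaved in the same operation.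

**Step 5**
Reactants: 5 (1S,2S,3R)-3-(hydroxymethyl)-1,3-dimethyl-2-(3-oxobutyl)cyclohexane-1-carboxylic acid
Product: 6 (1S,2S,3R)-3-formyl-1,3-dimethyl-2-(3-oxobutyl)cyclohexane-1-carboxylic acid
Conditions: Dess–Martin periodinane (1.3 equiv), CH2Cl2, 0 °C → rt, 1 h; used at once
Reagents that add atoms: none
Why: Dess–Martin oxidation turns the neopentyl alcohol into a non‑enolisable aldehyde under neutral conditions that leave the ketone and acid alone.

**Step 6**
Reactants: 7 methyl hydrogen (S)-3-methylglutarate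
Product: 9 (S)-4-methyltetrahydro-2H-pyran-2-one, via methyl (S)-5-hydroxy-3-methylpentanoate 8 (not isolated)
Conditions: BH3·SMe2 (1.1 equiv), THF, 0 °C → rt; H2O; then p‑TsOH (cat.), toluene, 80 °C
Reagents that add atoms: none
Why: Chemoselective borane reduction of the acid beside the ester, then acid‑catalysed lactonisation; the stereocentre is β to both carbonyls and cannot epimerise.

**Step 7**
Reactants: 9 (S)-4-methyltetrahydro-2H-pyran-2-one
Product: 11 (R)-(4-carboxy-3-methylbutyl)triphenylphosphonium bromide, via (R)-5-bromo-3-methylpentanoic acid 10 (not isolated)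
Conditions: Ph3P·HBr (1.0 equiv), neat melt, 160 °C, 4 h
Reagents that add atoms: triphenylphosphine hydrobromide (Br.c1ccc(cc1)P(c1ccccc1)c1ccccc1)
Why: HBr opens the δ‑lactone by SN2 at O–CH2 and PPh3 then displaces bromide (phosphonium salt formation); the stereocentre is not involved and only its CIP label changes.

**Step 8**
Reactants: 6 (1S,2S,3R)-3-formyl-1,3-dimethyl-2-(3-oxobutyl)cyclohexane-1-carboxylic acid; 11 (R)-(4-carboxy-3-methylbutyl)triphenylphosphonium bromide
Product: 13 (1S,2S,3S)-3-[(1Z,4S)-5-carboxy-4-methylpent-1-en-1-yl]-1,3-dimethyl-2-(3-oxobutyl)cyclohexane-1-carboxylic acid, via carboxylate ylide 12 (not isolated)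
Conditions: 11 (2.5 equiv), NaHMDS (5.0 equiv), THF, 0 °C, 30 min; then 6, −78 → −20 °C; aq. HCl
Reagents that add atoms: none
Why: Z‑selective Wittig olefination by a non‑stabilised carboxylate ylide, which at −78 °C adds to the aldehyde far faster than it attacks or enolises the methyl ketone; the alkene geometry is lost later, so it is of no stereochemical consequence.

**Step 9**
Reactants: 13 (1S,2S,3S)-3-[(1Z,4S)-5-carboxy-4-methylpent-1-en-1-yl]-1,3-dimethyl-2-(3-oxobutyl)cyclohexane-1-carboxylic acid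
Product: 14 (3S)-5-[(1S,2S,4aS,5S,8aR)-5-carboxy-2-hydroxy-2,5,8a-trimethyldecahydronaphthalen-1-yl]-3-methylpentanoic acid
Conditions: undivided cell, Mg anode, Sn‑plate (or graphite‑felt) cathode, Bu4NBr (0.1 M), DMF, t‑BuOH (3 equiv), 0.02 M in 13, constant current 5 mA cm−2, 5–6 F mol−1, 0 °C → rt; then 1 M HCl
Reagents that add atoms: none
Why: Proposed new method: cathodic one‑electron reduction of the unactivated methyl ketone of the free diacid (whose two CO2H protons are discharged first as H2, leaving the Mg dicarboxylate) gives a Mg‑bound ketyl radical anion that adds 6‑exo‑trig to the non‑activated internal Z‑alkene next to the quaternary carbon through a chair transition state built on the two equatorial arms of ring A (bulky O–Mg equatorial and trans to the C‑9 chain, C‑8 methyl axial), after which the secondary C‑11 radical is reduced and protonated, so ring B closes as the trans‑decalin with C‑8 (S) and C‑9 (S) set by C‑5 and C‑10; the closest known reactions are the electroreductive cyclisation of terminal olefinic ketones and SmI2 ketyl–olefin cyclisations, neither shown for an internal, neopentyl alkene on an unprotected diacid.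

**Step 10**
Reactants: 14 (3S)-5-[(1S,2S,4aS,5S,8aR)-5-carboxy-2-hydroxy-2,5,8a-trimethyldecahydronaphthalen-1-yl]-3-methylpentanoic acid
Product: 15 (1S,2S,4aS,5S,8aR)-1-[(3S)-5-hydroxy-3-methylpentyl]-5-(hydroxymethyl)-2,5,8a-trimethyldecahydronaphthalen-2-ol
Conditions: LiAlH4 (6 equiv), THF, reflux, 12 h; Rochelle salt work-up
Reagents that add atoms: none
Why: LiAlH4 reduces both carboxylic acids (the hindered C‑18 acid needs reflux, as in step 1) to the C‑15 and C‑18 primary alcohols without touching the tertiary alcohol or any stereocentre.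

**Step 11**
Reactants: 15 (1S,2S,4aS,5S,8aR)-1-[(3S)-5-hydroxy-3-methylpentyl]-5-(hydroxymethyl)-2,5,8a-trimethyldecahydronaphthalen-2-ol
Product: 16 allyl (3S)-5-[(1S,2S,4aS,5S,8aR)-2-hydroxy-5-(hydroxymethyl)-2,5,8a-trimethyldecahydronaphthalen-1-yl]-3-methylpentyl malonate
Conditions: allyl hydrogen malonate (1.05 equiv), DCC (1.1 equiv), DMAP (5 mol %), CH2Cl2, −20 → 0 °C
Reagents that add atoms: allyl hydrogen malonate (C=CCOC(=O)CC(=O)O)
Why: Steglich esterification at low temperature acylates the unhindered C‑15 primary alcohol much faster than the neopentyl C‑18 alcohol or the tertiary C‑8 alcohol.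

**Step 12**
Reactants: 16 allyl (3S)-5-[(1S,2S,4aS,5S,8aR)-2-hydroxy-5-(hydroxymethyl)-2,5,8a-trimethyldecahydronaphthalen-1-yl]-3-methylpentyl malonate
Product: 17 allyl (3S)-5-[(1S,2S,4aS,5S,8aR)-2-hydroxy-2,5,8a-trimethyl-5-({[(2Z)-2-methylbut-2-enoyl]oxy}methyl)decahydronaphthalen-1-yl]-3-methylpentyl malonate
Conditions: angelic acid (3 equiv), 2,4,6-trichlorobenzoyl chloride (3 equiv), Et3N (3 equiv), toluene, rt, 2 h; then 16, 75 °C, 24 h (no DMAP)
Reagents that add atoms: angelic acid (C/C=C(/C)C(=O)O)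
Why: Yamaguchi‑type mixed‑anhydride acylation run without a nucleophilic catalyst esterifies the neopentyl C‑18 alcohol while avoiding the addition–elimination pathway that isomerises angelate to tiglate; the tertiary C‑8 alcohol does not react.

**Step 13**
Reactants: 17 allyl (3S)-5-[(1S,2S,4aS,5S,8aR)-2-hydroxy-2,5,8a-trimethyl-5-({[(2Z)-2-methylbut-2-enoyl]oxy}methyl)decahydronaphthalen-1-yl]-3-methylpentyl malonate
Product: 18 3-{[(3S)-5-[(1S,2S,4aS,5S,8aR)-2-hydroxy-2,5,8a-trimethyl-5-({[(2Z)-2-methylbut-2-enoyl]oxy}methyl)decahydronaphthalen-1-yl]-3-methylpentyl]oxy}-3-oxopropanoic acid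
Conditions: Pd(PPh3)4 (5 mol %), morpholine (3 equiv), THF, rt, 1 h; cold aq. NaHSO4
Reagents that add atoms: none
Why: Tsuji–Trost de‑allylation under neutral conditions frees the malonic half acid without affecting the angelate, the tertiary alcohol or the second malonate ester linkage.

**Compound list**
1 | dehydroabietic acid | CC(C)C1=CC2=C(C=C1)[C@]3(CCC[C@@]([C@@H]3CC2)(C)C(=O)O)C | starting material
2 | dehydroabietinol | CC(C)C1=CC2=C(C=C1)[C@]3(CCC[C@@]([C@@H]3CC2)(C)CO)C | intermediate
3 | dehydroabietyl acetate | CC(C)C1=CC2=C(C=C1)[C@]3(CCC[C@@]([C@@H]3CC2)(C)COC(C)=O)C | intermediate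
4 | (1S,2S,3R)-3-(acetoxymethyl)-2-(2-carboxyethyl)-1,3-dimethylcyclohexane-1-carboxylic acid | OC(=O)[C@@]1(C)CCC[C@@](C)(COC(C)=O)[C@@H]1CCC(=O)O | intermediate
5 | (1S,2S,3R)-3-(hydroxymethyl)-1,3-dimethyl-2-(3-oxobutyl)cyclohexane-1-carboxylic acid | OC(=O)[C@@]1(C)CCC[C@@](C)(CO)[C@@H]1CCC(C)=O | intermediate
6 | (1S,2S,3R)-3-formyl-1,3-dimethyl-2-(3-oxobutyl)cyclohexane-1-carboxylic acid | OC(=O)[C@@]1(C)CCC[C@@](C)(C=O)[C@@H]1CCC(C)=O | intermediate
7 | methyl hydrogen (S)-3-methylglutarate [(3S)-5-methoxy-3-methyl-5-oxopentanoic acid] | OC(=O)C[C@H](C)CC(=O)OC | starting material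
8 | methyl (S)-5-hydroxy-3-methylpentanoate | OCC[C@H](C)CC(=O)OC | intermediate
9 | (S)-4-methyltetrahydro-2H-pyran-2-one | O=C1C[C@@H](C)CCO1 | intermediate
10 | (R)-5-bromo-3-methylpentanoic acid | OC(=O)C[C@@H](C)CCBr | intermediate
11 | (R)-(4-carboxy-3-methylbutyl)triphenylphosphonium bromide | [Br-].OC(=O)C[C@@H](C)CC[P+](c1ccccc1)(c1ccccc1)c1ccccc1 | intermediate
12 | sodium (R)-3-methyl-5-(triphenyl-λ5-phosphanylidene)pentanoate (carboxylate ylide) | [Na+].[O-]C(=O)C[C@@H](C)CC=P(c1ccccc1)(c1ccccc1)c1ccccc1 | intermediate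
13 | (1S,2S,3S)-3-[(1Z,4S)-5-carboxy-4-methylpent-1-en-1-yl]-1,3-dimethyl-2-(3-oxobutyl)cyclohexane-1-carboxylic acid | OC(=O)[C@@]1(C)CCC[C@@](C)(/C=C\C[C@H](C)CC(=O)O)[C@@H]1CCC(C)=O | intermediate
14 | (3S)-5-[(1S,2S,4aS,5S,8aR)-5-carboxy-2-hydroxy-2,5,8a-trimethyldecahydronaphthalen-1-yl]-3-methylpentanoic acid | OC(=O)[C@@]1(C)CCC[C@]2(C)[C@@H]1CC[C@](C)(O)[C@H]2CC[C@H](C)CC(=O)O | intermediate
15 | (1S,2S,4aS,5S,8aR)-1-[(3S)-5-hydroxy-3-methylpentyl]-5-(hydroxymethyl)-2,5,8a-trimethyldecahydronaphthalen-2-ol | OC[C@@]1(C)CCC[C@]2(C)[C@@H]1CC[C@](C)(O)[C@H]2CC[C@H](C)CCO | intermediate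
16 | allyl (3S)-5-[(1S,2S,4aS,5S,8aR)-2-hydroxy-5-(hydroxymethyl)-2,5,8a-trimethyldecahydronaphthalen-1-yl]-3-methylpentyl malonate | OC[C@@]1(C)CCC[C@]2(C)[C@@H]1CC[C@](C)(O)[C@H]2CC[C@H](C)CCOC(=O)CC(=O)OCC=C | intermediate
17 | allyl (3S)-5-[(1S,2S,4aS,5S,8aR)-2-hydroxy-2,5,8a-trimethyl-5-({[(2Z)-2-methylbut-2-enoyl]oxy}methyl)decahydronaphthalen-1-yl]-3-methylpentyl malonate | C/C=C(/C)C(=O)OC[C@@]1(C)CCC[C@]2(C)[C@@H]1CC[C@](C)(O)[C@H]2CC[C@H](C)CCOC(=O)CC(=O)OCC=C | intermediate
18 | CNP0286290.1, 3-{[(3S)-5-[(1S,2S,4aS,5S,8aR)-2-hydroxy-2,5,8a-trimethyl-5-({[(2Z)-2-methylbut-2-enoyl]oxy}methyl)decahydronaphthalen-1-yl]-3-methylpentyl]oxy}-3-oxopropanoic acid | C/C=C(/C)C(=O)OC[C@@]1(C)CCC[C@]2(C)[C@@H]1CC[C@](C)(O)[C@H]2CC[C@H](C)CCOC(=O)CC(=O)O | target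

**Step count**
Total: 13 steps. Longest linear sequence: 11 steps (1 → 18 through steps 1–5 and 8–13); the side chain branch is steps 6–7.

**Three steps most likely to fail**

Step 3 (arene degradation). Benzylic oxidation at C‑7 can compete with ring destruction and give 7‑oxo and chain‑shortened acids. The fallback sets out from 3 and first makes the ring electron‑rich so that ozone cleaves it cleanly. Friedel–Crafts acetylation (AcCl, AlCl3, CH2Cl2, 0 °C) gives 12-acetyldehydroabietyl acetate F1. Baeyer–Villiger oxidation (mCPBA, cat. TFA, CH2Cl2) gives 12-acetoxydehydroabietyl acetate F2. Selective aminolysis of the aryl ester (pyrrolidine, CH2Cl2, 0 °C) gives 12-hydroxydehydroabietyl acetate F3. Ozonolysis of the phenol ring (O3, CH2Cl2/MeOH, −78 °C; then H2O2/HCO2H) returns to the route at 4.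

Step 4 (MeLi). One operation has to tell two carboxylates apart and unmask the alcohol, so incomplete conversion or attack at the ring carboxylate is possible. The fallback sets out from 4. Selective amidation of the unhindered chain acid (MeNHOMe·HCl, EDC, HOBt, i‑Pr2NEt, CH2Cl2, 0 °C) gives the chain N-methoxy-N-methylamide of 4 F4. MeMgBr (5 equiv, THF, 0 °C) then converts the Weinreb amide to the methyl ketone and cleaves the acetate, returning to the route at 5.

Step 9 (the proposed new electroreductive cyclisation). The ketyl may be reduced to the open‑chain carbinol or pinacol, and the C‑8 epimer (O axial, methyl equatorial) is a plausible competitor because it avoids the 1,3‑diaxial methyl pair. The fallback uses known chemistry and sets out from 13. Methylation (MeI, K2CO3, DMF) gives the dimethyl ester of 13 F5. A stoichiometric SmI2 ketyl–olefin cyclisation (SmI2 3 equiv, HMPA, t‑BuOH, THF, rt), in which the very large O–Sm(HMPA)n group takes the equatorial position, gives the dimethyl ester of 14 F6. LiAlH4 (THF, reflux) reduces both esters and the route is rejoined at 15.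

**Further compounds**
F1 | step 3 | 12-acetyldehydroabietyl acetate | CC(C)C1=CC2=C(C=C1C(C)=O)[C@]3(CCC[C@@]([C@@H]3CC2)(C)COC(C)=O)C
F2 | step 3 | 12-acetoxydehydroabietyl acetate | CC(C)C1=CC2=C(C=C1OC(C)=O)[C@]3(CCC[C@@]([C@@H]3CC2)(C)COC(C)=O)C
F3 | step 3 | 12-hydroxydehydroabietyl acetate | CC(C)C1=CC2=C(C=C1O)[C@]3(CCC[C@@]([C@@H]3CC2)(C)COC(C)=O)C
F4 | step 4 | chain N-methoxy-N-methylamide of 4 | OC(=O)[C@@]1(C)CCC[C@@](C)(COC(C)=O)[C@@H]1CCC(=O)N(C)OC
F5 | step 9 | dimethyl ester of 13 | COC(=O)[C@@]1(C)CCC[C@@](C)(/C=C\C[C@H](C)CC(=O)OC)[C@@H]1CCC(C)=O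
F6 | step 9 | dimethyl ester of 14 | COC(=O)[C@@]1(C)CCC[C@]2(C)[C@@H]1CC[C@](C)(O)[C@H]2CC[C@H](C)CC(=O)OC
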